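**Retrosynthetic overview**
- Target ⇐ type‑A bicyclic PPAP (C3‑prenyl, 7‑endo‑prenyl, C5‑geranyl): one Mn(III)/Cu(II) radical cascade makes C3–C10 (7‑exo) and C14–C13 (5‑exo), closing the seven‑membered cage ring and the cyclopentane together.
- Bicyclic PPAP ⇐ dearomatised monocyclic acylphloroglucinol: cationic C1–C8 closure from a tertiary carbinol gives the bicyclo[3.3.1]nonane; C3‑prenyl is added afterwards by Tsuji–Trost allylation.
- Monocycle ⇐ 3‑geranyl‑5‑iodo‑2,4,6‑trihydroxybenzophenone + a primary triflate from (S)‑lavandulol: alkylative dearomatisation builds quaternary C5; the iodine is a traceless block at C3 for both C–C bond formations.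
- Ring order: arene‑derived trione ring → C1/C8/C7/C6/C5/C9 ring → seven‑membered ring and cyclopentane in the same operation.
- Absolute configuration comes from C7 of (S)‑lavandulol; C1 follows from ring closure; C3, C10 and C13 are set in the cascade. C5 is not controlled (about 1:1); the wrong epimer is removed after the cationic cyclisation.

Assumption: (S)‑(+)‑lavandulol is bought enantiopure; if only the cheap racemate is available, one lipase acylation leaves the (S)‑alcohol.
Atom labels: PPAP numbering C1–C9 (C1 benzoyl bridgehead, C5 geranyl bridgehead, C8 CMe2, C9 bridging C=O); C10 = CH joining C3 to C11H2 (on C7); C12H2 (on C3), C13H (isopropenyl) and C14 (CMe2) complete the cyclopentane C3–C12–C13–C14–C10.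

**Step 1**
Reactants: 1 (S)-lavandulol [(2S)-5-methyl-2-(prop-1-en-2-yl)hex-4-en-1-ol]
Product: 2 (2R)-3-methyl-2-(3-methylbut-2-en-1-yl)butane-1,3-diol
Conditions: Co(acac)2 (20 mol%), PhSiH3 (2.2 equiv), O2 (1 atm), THF, 0 °C → rt
Reagents that add atoms: dioxygen, O=O
Why: Mukaiyama hydration (metal‑hydride H‑atom transfer, O2 trapping) is Markovnikov and faster at the 1,1‑disubstituted isopropenyl alkene than at the trisubstituted prenyl alkene, so only the former is hydrated; the stereocentre is untouched (S→R is a CIP priority change only).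

**Step 2**
Reactants: 2 (2R)-3-methyl-2-(3-methylbut-2-en-1-yl)butane-1,3-diol
Product: 3 (2R)-3-hydroxy-3-methyl-2-(3-methylbut-2-en-1-yl)butyl trifluoromethanesulfonate
Conditions: Tf2O (1.05 equiv), 2,6-lutidine, CH2Cl2, −78 °C; used cold and crude
Reagents that add atoms: trifluoromethanesulfonic anhydride, O=S(=O)(OS(=O)(=O)C(F)(F)F)C(F)(F)F
Why: O‑sulfonylation at −78 °C is much faster at the primary than at the hindered tertiary hydroxyl, giving the reactive primary triflate needed for C‑alkylation without touching the stereocentre.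

**Step 3**
Reactants: 4 2,4,6-trihydroxybenzophenone; 5 geranyl bromide [(2E)-1-bromo-3,7-dimethylocta-2,6-diene]
Product: 6 3-geranyl-2,4,6-trihydroxybenzophenone
Conditions: 10% aq. KOH, 0 °C, 4 in excess
Reagents that add atoms: none
Why: C‑alkylation of the ambident phloroglucinol phenolate in water by the allylic bromide occurs at one of the two equivalent free ring carbons, excess 4 limiting bis‑geranylation; no stereocentre is formed.

**Step 4**
Reactants: 6 3-geranyl-2,4,6-trihydroxybenzophenone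
Product: 7 3-geranyl-5-iodo-2,4,6-trihydroxybenzophenone
Conditions: I2 (1.0 equiv), NaHCO3, THF–H2O, 0 °C, dark
Reagents that add atoms: iodine, II
Why: electrophilic aromatic iodination of the phloroglucinol phenolate at its only free ring carbon is far faster than iodonium attack on the alkenes, and the iodine then blocks this carbon in steps 5 and 6.

**Step 5**
Reactants: 7 3-geranyl-5-iodo-2,4,6-trihydroxybenzophenone; 3 (2R)-3-hydroxy-3-methyl-2-(3-methylbut-2-en-1-yl)butyl trifluoromethanesulfonate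
Product: 8 (6R)-2-benzoyl-6-geranyl-3,5-dihydroxy-6-[(2R)-3-hydroxy-3-methyl-2-(3-methylbut-2-en-1-yl)butyl]-4-iodocyclohexa-2,4-dien-1-one
Conditions: LiHMDS (3.1 equiv), THF, −78 °C; 3 (1.2 equiv), −78 → −20 °C; 1 M HCl
Reagents that add atoms: none
Why: alkylative dearomatisation of the lithium triphenolate can form a C–C bond only at the geranyl‑bearing carbon because the other two ring carbons carry benzoyl and iodine, which creates quaternary C5 (ring C6) without facial control (about 1:1 with the 6S epimer, carried on and removed after step 6) while the side‑chain centre comes unchanged from 3.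

**Step 6**
Reactants: 8 (6R)-2-benzoyl-6-geranyl-3,5-dihydroxy-6-[(2R)-3-hydroxy-3-methyl-2-(3-methylbut-2-en-1-yl)butyl]-4-iodocyclohexa-2,4-dien-1-one
Product: 11 (1S,5R,7R)-1-benzoyl-5-geranyl-4-hydroxy-8,8-dimethyl-7-(3-methylbut-2-en-1-yl)bicyclo[3.3.1]non-3-ene-2,9-dione, via tertiary mesylate 9 (not isolated), via iodo bicycle 10 (not isolated)
Conditions: MsCl (1.3 equiv), Et3N (4 equiv), CH2Cl2, −40 °C → rt; then aq. Na2SO3, AcOH, 0 °C; chromatography
Reagents that add atoms: none
Why: biomimetic cationic cyclisation in which the tertiary mesylate ionises and the β‑triketonate is alkylated at the benzoyl‑bearing carbon (the only carbon nucleophile left, since C3 carries iodine), so C1 is fixed by the ring closure and the preset C5/C7 centres put the C7‑prenyl endo, the C5 epimer of 8 giving the separable 7‑exo isomer, after which sulfite removes the iodine by halophilic reduction.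

**Step 7**
Reactants: 11 (1S,5R,7R)-1-benzoyl-5-geranyl-4-hydroxy-8,8-dimethyl-7-(3-methylbut-2-en-1-yl)bicyclo[3.3.1]non-3-ene-2,9-dione; 12 prenyl acetate (3-methylbut-2-en-1-yl acetate)
Product: 13 (1R,5R,7R)-1-benzoyl-5-geranyl-4-hydroxy-8,8-dimethyl-3,7-bis(3-methylbut-2-en-1-yl)bicyclo[3.3.1]non-3-ene-2,9-dione
Conditions: Pd(PPh3)4 (5 mol%), THF, 40 °C, 12 (1.0 equiv)
Reagents that add atoms: none
Why: Tsuji–Trost allylation in which the soft, acidic diketonate attacks the less substituted terminus of the π‑prenyl‑palladium complex to give the linear C3‑prenyl compound under neutral conditions that spare the bridgehead benzoyl triketone; no stereocentre is formed (C1 changes from S to R by CIP priority only).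

**Step 8**
Reactants: 13 (1R,5R,7R)-1-benzoyl-5-geranyl-4-hydroxy-8,8-dimethyl-3,7-bis(3-methylbut-2-en-1-yl)bicyclo[3.3.1]non-3-ene-2,9-dione
Product: 14 target CNP0110731.1 (1S,3S,5R,7R,10S,13S in the labels above)
Conditions: Mn(OAc)3·2H2O (2.2 equiv), Cu(OAc)2·H2O (0.5 equiv), degassed AcOH, rt
Reagents that add atoms: none
Why: Mn(III)‑based oxidative free‑radical cyclisation in which the C3 radical adds 7‑exo‑trig to the endo C7‑prenyl alkene with the CMe2 end turned to the less hindered C4/C6 side (sets C3 and C10), the tertiary C14 radical closes 5‑exo‑trig onto the C3‑prenyl alkene with the new substituent trans to C11 (Beckwith–Houk, sets C13), and Cu(II) oxidises the last tertiary radical to the isopropenyl group.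

**Compound list**
1 | (S)-lavandulol, (2S)-5-methyl-2-(prop-1-en-2-yl)hex-4-en-1-ol | OC[C@@H](CC=C(C)C)C(C)=C | starting material
2 | (2R)-3-methyl-2-(3-methylbut-2-en-1-yl)butane-1,3-diol | OC[C@@H](CC=C(C)C)C(C)(C)O | intermediate
3 | (2R)-3-hydroxy-3-methyl-2-(3-methylbut-2-en-1-yl)butyl trifluoromethanesulfonate | FC(F)(F)S(=O)(=O)OC[C@@H](CC=C(C)C)C(C)(C)O | intermediate
4 | 2,4,6-trihydroxybenzophenone | O=C(c1ccccc1)c1c(O)cc(O)cc1O | starting material
5 | geranyl bromide, (2E)-1-bromo-3,7-dimethylocta-2,6-diene | BrC/C=C(\C)CCC=C(C)C | starting material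
6 | 3-geranyl-2,4,6-trihydroxybenzophenone | O=C(c1ccccc1)c1c(O)cc(O)c(C/C=C(\C)CCC=C(C)C)c1O | intermediate
7 | 3-geranyl-5-iodo-2,4,6-trihydroxybenzophenone | O=C(c1ccccc1)c1c(O)c(I)c(O)c(C/C=C(\C)CCC=C(C)C)c1O | intermediate
8 | (6R)-2-benzoyl-6-geranyl-3,5-dihydroxy-6-[(2R)-3-hydroxy-3-methyl-2-(3-methylbut-2-en-1-yl)butyl]-4-iodocyclohexa-2,4-dien-1-one | IC1=C(O)[C@@](C/C=C(\C)CCC=C(C)C)(C[C@@H](CC=C(C)C)C(C)(C)O)C(=O)C(C(=O)c2ccccc2)=C1O | intermediate
9 | tertiary methanesulfonate of 8 | IC1=C(O)[C@@](C/C=C(\C)CCC=C(C)C)(C[C@@H](CC=C(C)C)C(C)(C)OS(C)(=O)=O)C(=O)C(C(=O)c2ccccc2)=C1O | intermediate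
10 | (1S,5R,7R)-1-benzoyl-5-geranyl-4-hydroxy-3-iodo-8,8-dimethyl-7-(3-methylbut-2-en-1-yl)bicyclo[3.3.1]non-3-ene-2,9-dione (7-endo) | IC1=C(O)[C@@]2(C/C=C(\C)CCC=C(C)C)C[C@@H](CC=C(C)C)C(C)(C)[C@](C(=O)c3ccccc3)(C2=O)C1=O | intermediate
11 | (1S,5R,7R)-1-benzoyl-5-geranyl-4-hydroxy-8,8-dimethyl-7-(3-methylbut-2-en-1-yl)bicyclo[3.3.1]non-3-ene-2,9-dione (7-endo) | C1=C(O)[C@@]2(C/C=C(\C)CCC=C(C)C)C[C@@H](CC=C(C)C)C(C)(C)[C@](C(=O)c3ccccc3)(C2=O)C1=O | intermediate
12 | prenyl acetate, 3-methylbut-2-en-1-yl acetate | CC(C)=CCOC(C)=O | starting material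
13 | (1R,5R,7R)-1-benzoyl-5-geranyl-4-hydroxy-8,8-dimethyl-3,7-bis(3-methylbut-2-en-1-yl)bicyclo[3.3.1]non-3-ene-2,9-dione (7-endo, drawn enol tautomer) | CC(C)=CCC1=C(O)[C@@]2(C/C=C(\C)CCC=C(C)C)C[C@@H](CC=C(C)C)C(C)(C)[C@](C(=O)c3ccccc3)(C2=O)C1=O | intermediate
14 | CNP0110731.1: 1-benzoyl-5-geranyl-8,8-dimethylbicyclo[3.3.1]nonane-2,4,9-trione with C3 and C7 bridged by C10H–C11H2 and a cyclopentane C3–C12H2–C13H(isopropenyl)–C14Me2–C10 fused on C3–C10; 1S,3S,5R,7R,10S,13S | C=C(C)[C@@H]1C[C@@]23C(=O)[C@@]4(C/C=C(\C)CCC=C(C)C)C[C@@H](C[C@H]2C1(C)C)C(C)(C)[C@](C(=O)c1ccccc1)(C4=O)C3=O | target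

**Totals**
Total step count: 8. Longest linear sequence: 6 (steps 1, 2, 5, 6, 7, 8 or 3, 4, 5, 6, 7, 8).

**Three steps most likely to fail**

Step 5. A β‑branched primary triflate with a free tertiary hydroxyl must alkylate a fully substituted ring carbon; O‑alkylation and loss of the triflate (oxetane) compete, and C5 forms unselectively. The fallback sets out from 4 and comes back at 8, with the two electrophiles changing roles. The triflate 3 is used on a free ring carbon of 4 (LiHMDS, THF) to give 3-[(2R)-3-hydroxy-3-methyl-2-(3-methylbut-2-en-1-yl)butyl]-2,4,6-trihydroxybenzophenone F1. Iodination as in step 4 gives its 5-iodo derivative F2. The reactive allylic bromide 5 (aq. KOH, 0 °C) then dearomatises F2 at the chain‑bearing carbon, the only one free of benzoyl and iodine, to give 8.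

Step 6. The tertiary cation may be captured by enol oxygen (pyran) or lose a proton, the enolate may be O‑sulfonylated, and the 7‑endo closure is the more strained one. The fallback sets out from 7 and 1 and comes back at 10, replacing the free carbocation by π‑acid catalysis. Lavandulol 1 is converted directly (Tf2O, 2,6‑lutidine) into (S)-lavandulyl trifluoromethanesulfonate F3. Alkylative dearomatisation of 7 with F3 under the step 5 conditions gives (6R)-2-benzoyl-6-geranyl-3,5-dihydroxy-4-iodo-6-[(2R)-5-methyl-2-(prop-1-en-2-yl)hex-4-en-1-yl]cyclohexa-2,4-dien-1-one F4. A cationic gold(I) catalyst (JohnPhosAuCl/AgOTf, toluene, 60 °C) then effects Markovnikov 6‑exo hydroalkylation of the isopropenyl alkene by C1 to give 10, which is deiodinated as in step 6.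

Step 8. Cu(II) may oxidise the C14 radical before the 5‑exo closure, the C3 radical may find the geranyl alkene, and the C10/C13 selectivity rests on conformational arguments. The fallback sets out from 13 and comes back at 14, generating the C3 radical by C–I homolysis instead of enol oxidation. NIS (CH2Cl2, 0 °C) iodinates C3 from the exo face to give 1-benzoyl-5-geranyl-3-iodo-8,8-dimethyl-3,7-bis(3-methylbut-2-en-1-yl)bicyclo[3.3.1]nonane-2,4,9-trione F5 (the C3 configuration is lost on homolysis). Blue‑light irradiation with Co(dmgH)2(py)Cl (10 mol%) and i‑Pr2NEt in MeCN triggers the same 7‑exo/5‑exo cascade, and cobalt‑mediated β‑hydrogen abstraction from a methyl group ends it at the isopropenyl group of 14.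

**Further compounds**
F1 | step 5 | 3-[(2R)-3-hydroxy-3-methyl-2-(3-methylbut-2-en-1-yl)butyl]-2,4,6-trihydroxybenzophenone | O=C(c1ccccc1)c1c(O)cc(O)c(C[C@@H](CC=C(C)C)C(C)(C)O)c1O
F2 | step 5 | 3-[(2R)-3-hydroxy-3-methyl-2-(3-methylbut-2-en-1-yl)butyl]-5-iodo-2,4,6-trihydroxybenzophenone | O=C(c1ccccc1)c1c(O)c(I)c(O)c(C[C@@H](CC=C(C)C)C(C)(C)O)c1O
F3 | step 6 | (S)-lavandulyl trifluoromethanesulfonate, (2S)-5-methyl-2-(prop-1-en-2-yl)hex-4-en-1-yl trifluoromethanesulfonate | FC(F)(F)S(=O)(=O)OC[C@@H](CC=C(C)C)C(C)=C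
F4 | step 6 | (6R)-2-benzoyl-6-geranyl-3,5-dihydroxy-4-iodo-6-[(2R)-5-methyl-2-(prop-1-en-2-yl)hex-4-en-1-yl]cyclohexa-2,4-dien-1-one | IC1=C(O)[C@@](C/C=C(\C)CCC=C(C)C)(C[C@@H](CC=C(C)C)C(C)=C)C(=O)C(C(=O)c2ccccc2)=C1O
F5 | step 8 | 1-benzoyl-5-geranyl-3-iodo-8,8-dimethyl-3,7-bis(3-methylbut-2-en-1-yl)bicyclo[3.3.1]nonane-2,4,9-trione, iodine exo | I[C@]1(CC=C(C)C)C(=O)[C@@]2(C/C=C(\C)CCC=C(C)C)C[C@@H](CC=C(C)C)C(C)(C)[C@](C(=O)c3ccccc3)(C2=O)C1=O
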